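Picture the vessel: a stirred flask of starting complex and leaving ligand, where incoming ligand replaces leaving ligand on the complex.

| setting | theta | zeta | delta | Sunday's | Thursday's | Saturday's |
|---|---|---|---|---|---|---|
| starting complex | 20 mM | 20 mM | 20 mM | 20 mM (fed, over 40 min) | 20 mM | 20 mM |
| incoming ligand | 0.60 equiv | 0.40 equiv | 0.90 equiv | 0.600 equiv | 0.600 equiv | 0.600 equiv (fed, over 40 min) |
| leaving ligand | 2 equiv | 2 equiv | 2 equiv | 2.00 equiv | 2.00 equiv | 2.00 equiv |
| remark | run made earlier | run made earlier | run made earlier | all else is in the flask from the start; the feed brings no volume worth counting | everything together at the start | all else is in the flask from the start; the feed brings no volume worth counting |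
| time |  |  |  | 50 min | 50 min | 50 min |

| run | time / min | complex with one exchanged / % | starting complex / % |
|---|---|---|---|
| theta | 4.00 | 14.7 | 85.1 |
| theta | 6.00 | 17.9 | 82.4 |
| theta | 12.0 | 21.8 | 77.9 |
| theta | 20.0 | 23.7 | 75.1 |
| theta | 30.0 | 25.7 | 74.3 |
| theta | 50.0 | 24.8 | 74.6 |
| zeta | 8.00 | 15.9 | 84.5 |
| zeta | 15.0 | 18.7 | 81.1 |
| zeta | 25.0 | 20.2 | 79.6 |
| zeta | 30.0 | 20.2 | 79.9 |
| zeta | 40.0 | 19.9 | 79.8 |
| zeta | 50.0 | 20.4 | 79.6 |
| delta | 3.00 | 15.8 | 82.8 |
| delta | 10.0 | 25.6 | 72.9 |
| delta | 20.0 | 29.0 | 70.5 |
| delta | 25.0 | 29.4 | 70.7 |
| delta | 40.0 | 30.0 | 69.7 |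
| delta | 50.0 | 29.9 | 70.0 |

(readings scatter by 0.5 percentage points)



1. which flask leads in amount of complex with one exchanged, in percent of the starting complex charged ("all alike" within 1.5 percentage points) (Sunday's / Thursday's / Saturday's / all alike)
2. how much complex with one exchanged is there at the end, in percent of the starting complex charged: Sunday's
3. how much complex with one exchanged is there at the end, in percent of the starting complex charged: Thursday's
4. how much complex with one exchanged is there at the end, in percent of the starting complex charged: Saturday's

Read the plateaus first. Suspect an equilibrium, and test it: the ratio of products to reactants, read at the plateau, is 2.88 for zeta, 2.19 for theta and 1.63 for delta. It drifts, so drop it and suppose the ligand goes elsewhere.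

Theta levels at 25.2%, which gives 1.38 for the waste number: incoming ligand charged but not found in complex with one exchanged, per unit found there (a selectivity factor). Divide it by the charge: zeta gives 2.40, theta 2.29, delta 2.23. So, in these batches, the waste number grows in step with the ligand charged; read that as waste following the ligand standing. Thursday's repeats theta: expect 25.2%.

Now object: how far does a feed lower the standing ligand? Count half-lives. Theta's reading at 4.00 min lies 1.26 half-lives along, so one lasts 3.18 min. Multiply the lifetime by one plus the waste number to get the exchange lifetime, 10.9 min. Take a batch's mean standing ligand as its charge over 2, then set Saturday's feed equal to exchange plus waste and solve the quadratic. The waste number comes to 0.500, and the estimate of complex with one exchanged to 40.0%.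

Object again: in Saturday's flask exchange needs the complex, and the complex thins as it reacts. Redo it with the mean complex, 80.0% of the charge. The waste number rises to 0.692; commit to 35.5% for Saturday's, above Thursday's.

The forecast differs, holding that “Feeding wastes the active period”. It gives 4.4% for Sunday's, 25% for Thursday's and 8.6% for Saturday's, with Thursday's leading.

The flasks give 9.16% for Sunday's, 25.1% for Thursday's and 35.2% for Saturday's, so Saturday's leads, above the top of the forecast's range for Saturday's, 16%.

    complex with two exchanged + incoming ligand ⇌ leaving ligand + complex with three exchanged (K = 3.50, k = 5.60 M⁻¹ min⁻¹)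
    starting complex + incoming ligand ⇌ leaving ligand + complex with one exchanged (K = 68.0, k = 6.50 M⁻¹ min⁻¹)
    complex with three exchanged + incoming ligand ⇌ leaving ligand + complex with four exchanged (K = 7.30, k = 1.00 M⁻¹ min⁻¹)
    complex with one exchanged + incoming ligand ⇌ leaving ligand + complex with two exchanged (K = 1.90, k = 0.570 M⁻¹ min⁻¹)
    2 incoming ligand → homo dimer (k = 15.0 M⁻¹ min⁻¹)

Thursday's waste number is 1.39 against theta's 1.38; Saturday's is 0.704 against the reckoned 0.692. Repeat the reckoning on the neighbour, Saturday's flask with 1.50 equiv of incoming ligand. The first pass gives 0.957, the mean complex is 61.7%, and the second pass gives 1.77, hence 54.1%. That neighbour gives 56.0%, a waste number of 1.68.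

The earlier runs and the new flask are simulated for an exercise; scatter was added.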